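## Analysis of the target

The target consists of two 7-methoxycoumarins held by a 3,6-dimethylcyclohex-2-ene (ring C). Coumarin A is bonded through C6 to the tertiary carbon C1' of ring C. Coumarin B is bonded through C8 and an (E)-ethene-1,2-diyl bridge to the quaternary carbon C6', which also carries a methyl group; the second methyl group sits on C3' of the C2'=C3' double bond. C1' and C6' are the only stereocentres and both are S, so the coumarin A substituent and the styryl-type substituent lie on the same face of ring C, with the C6' methyl group trans to the aryl group. Sensitive groups are the two lactones (cinnamate-type acceptors that do not survive hydrides, enolates or hydroxide), the trisubstituted ring alkene (acid-labile; a free phenol at C7 of coumarin A would add across it under acid) and the 1,5-diene array C3'=C2'–C1'–C6'–CH=CH, for which a thermal [3,3] shift is conceivable. The difficulty is twofold: a vicinal tertiary/quaternary pair, each centre bearing a bulky sp2 group in a cis relation, must be set with absolute control, and ring C must be attached at C6 of a 7-oxygenated coumarin, which electrophilic substitution of the intact heterocycle does not address selectively. The strategy rests on the benzene ring of coumarin A: C4a (carbon branch to C4), C5 (H), C6 (ring C), C7 (oxygen), C8 (H) and C8a (oxygen) show the pattern of a 2,4-dihydroxybenzoate. That is the pattern an unbranched 3,5-dioxo ester chain with a terminal aldehyde gives when the future C4a condenses with the future C5, so ring C can be finished first and carried into the arene on the chain carbon that becomes C6.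

## Retrosynthetic reasoning

Target 26 is first cut at the bond between C8 of coumarin B and the bridging CH carbon. This is the only bond that separates an achiral, easily made coumarin from the part holding all the stereochemistry; it gives terminal alkene 22 and aryl iodide 25. The forward Heck coupling must give the E alkene only. Because C6' is quaternary, β-hydride elimination can occur only on the aryl side and the double bond cannot migrate. Iodide 25 goes back through phenol 24 to 23, iodine entering at C8 ortho to the hydroxyl group before O-methylation.

In 22 the pyranone of coumarin A is cut at O1–C2 and C3=C4, which leads to salicylaldehyde 20. Closing this ring late keeps every strongly basic or reducing step ahead of the first lactone. The forward reaction must add two carbons and enforce the cis C3=C4 geometry; an intramolecular Wittig reaction of the phenol ester ylide 21 does this by ring constraint at moderate temperature. Aldehyde 20 is the redox-adjusted form (through alcohol 19) of ester 18, the mono-methyl ether of resorcylate 17. The methylation must distinguish two phenols, which the hydrogen bond of the ortho-hydroxyl to the ester allows.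

The benzene ring of 17 is cut between the ester-bearing carbon (future C4a) and the neighbouring CH (future C5). A doubly activated methylene and an aldehyde form exactly this bond by condensation. The cut unfolds the arene into the single chain of 15, masked as acetal 14, in which the two ketones are already the C7 and C8a oxygens and ring C hangs on the carbon that becomes C6. The gain is that the substitution pattern of coumarin A is written into the chain and cannot emerge as a regioisomer, and ring C enters with its stereocentres finished. The forward reaction must close through carbon and not through an enol oxygen, then aromatise via 16.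

Precursor 14 is cut at C4–C5 of the chain into the four-carbon nucleophile 12, made from 11, and aldehyde 10. The bond is formed as an aldol addition giving 13, followed by oxidation of the carbinol. An aldehyde is used as electrophile in place of ester 9 because 9 is α-branched and carries a β-methoxy leaving group. Under the strongly basic dianion, slow acylation would compete with enolisation and loss of methanol, whereas addition to a formyl group at low temperature is fast.

In 9, the precursor of 10 by partial reduction, the bond between the ester α-carbon and the acetal carbon is cut, leading to ester 7. The forward step adds the one-carbon unit already at the acetal level to silyl ketene acetal 8, so a free α-formyl ester is never handled.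

The ethenyl group of 7 is traced to the formyl group of 6 by a one-carbon olefination. The aldehyde is kept at this point because it is the activating group for the next disconnection.

Ring C of 6 is cut at C1'–C6' and C4'–C5' in a retro-Diels–Alder sense, giving diene 4 and the α-methyl enal 5. The ring double bond C2'=C3' lies where a [4+2] cycloaddition places it, and both diene substituents direct the same regiochemistry. The endo rule converts the E geometry of 4 into the cis relation of the C1' and C6' substituents, and a chiral Lewis acid can set the absolute configuration in the same step. The α-methyl group of 5 becomes the methyl group of the quaternary centre. Building the ring first and adding the side chain by conjugate addition would leave the relative configuration to the small steric difference between a methyl group and an unsaturated two-carbon group on the neighbouring quaternary carbon.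

Diene 4 is the deconjugated isomer of dienoate 3, which is cut at C2=C3 into enal 1 and phosphonate 2.

## Alternatives that were turned down

Alternative 1: Ring C would be closed by an Ireland–Claisen rearrangement.
- Disconnection: the acid (1R,2R)-2-(7-methoxy-2-oxochromen-6-yl)-1,4-dimethylcyclohex-3-ene-1-carboxylic acid A2 (aryl and carboxyl cis) is cut at C1'–C6' and C3' is reconnected to the carboxyl oxygen. This gives the six-membered lactone A1, whose carbinol carbon bears the C3' methyl group and the (E)-arylvinyl unit.
- Forward key step: the silyl ketene acetal of A1 rearranges through the boat forced by the lactone ring. It forms C1'–C6', breaks C3'–O and leaves C2'=C3' in place. The boat puts the aryl group of the E alkene on the side of the carboxyl bridge, hence the cis relation.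
- For: one carbinol centre controls both new stereocentres; ring C is made with the complete coumarin A already attached, so no arene has to be built.
- Against: A1 needs an enantiopure tertiary allylic carbinol. Its enolisation requires an amide base in the presence of the electrophilic coumarin lactone. The tertiary allylic ester ionises easily. A2 then needs several redox and olefination steps before the styrene exists.
- Comparison: it is stronger in stereochemical economy. The chosen route instead uses strong bases only before any lactone exists and takes both centres from one catalytic cycloaddition of two small achiral pieces.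

Alternative 2: Ring C would be closed by ring-closing metathesis.
- Disconnection: aldehyde A4, (1R,2R)-2-(7-methoxy-2-oxochromen-6-yl)-1,4-dimethylcyclohex-3-ene-1-carbaldehyde (aryl and formyl cis), is cut at C2'=C3' to the open-chain diene A3, whose two stereocentres come from an acyclic allylation.
- Forward key step: the second-generation Grubbs catalyst RuCl2(=CHPh)(H2IMes)(PCy3) initiates at the monosubstituted alkene on C1' and closes onto the 1,1-disubstituted terminus with loss of ethene.
- For: this is among the most dependable ring closures. It tolerates the aldehyde and the coumarin, and A4 carries the formyl group for the styrene directly.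
- Against: the stereochemical problem is only moved to A3. A vicinal tertiary/quaternary pair must be set in an open transition state between two prochiral partners, one an electron-poor coumarinyl allyl electrophile. Olefination of the neopentyl aldehyde A4 with a benzylic ylide of coumarin B would give E/Z mixtures.
- Comparison: its ring-closing step is safer than the aldol aromatisation chosen here, and no arene construction is needed. The chosen route instead fixes the relative configuration in a cyclic endo transition state and the bridge geometry by the Heck mechanism.

Alternative 3: A Danheiser benzannulation would build the benzene ring of coumarin B.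
- Disconnection: phenol A7, 6-{6-[(E)-2-(2-hydroxy-6-methoxyphenyl)ethenyl]-3,6-dimethylcyclohex-2-enyl}-7-methoxychromen-2-one, is cut at C8–C8a, C6–C7 and C4a–C8a into the methoxy enyne A5 and cyclobut-2-en-1-one A6.
- Forward key step: heating opens A6 to vinylketene, which adds [2+2] to the alkynyl ether of A5. Four-electron ring opening, six-electron electrocyclisation and tautomerisation give A7, with the substituent flanked by hydroxyl and methoxyl.
- For: the 1,2,3-substitution of the arene is fully controlled, and no metal-catalysed coupling is needed at the crowded C8.
- Against: A5 already contains ring C, both stereocentres and coumarin A, so the real difficulties are untouched. The key step is spent on a ring that the chosen route takes from commodity compound 23. A6 is volatile and unstable and the alkynyl ether fragile. The reaction needs about 80–120 °C in the presence of the 1,5-diene. A7 still lacks the pyranone, so ortho-formylation and lactonisation must follow.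
- Comparison: it is stronger only at the hindered aryl–alkene bond. The chosen route accepts a Heck coupling there and invests its ring construction in coumarin A, where it also solves the regiochemical attachment of ring C.

Key step: step 9

Remark: the antipode of the oxazaborolidinium catalyst in step 3 is assigned from the usual transition-state model for 2-substituted acroleins (formyl C–H···O binding, one enal face screened by a phenyl group); both antipodes are made from commercial (R)- or (S)-diphenylprolinol, so the absolute configuration is a matter of catalyst choice only.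

## Route

Step 1
Reactants: 1 3-methylbut-2-enal; 2 trimethyl phosphonoacetate
Product: 3 methyl (2E)-5-methylhexa-2,4-dienoate
Conditions: NaH, THF, 0 °C to rt
Reagents that add atoms: none
Why: Horner–Wadsworth–Emmons olefination: the sodium phosphonate anion adds to the aldehyde carbon of the enal and the stabilised adduct collapses to the (2E)-dienoate.

Step 2
Reactants: 3 methyl (2E)-5-methylhexa-2,4-dienoate
Product: 4 methyl (3E)-5-methylhexa-3,5-dienoate
Conditions: LiN(i-Pr)2, DMPU, THF, −78 °C; then AcOH, −78 °C
Reagents that add atoms: none
Why: Deconjugative protonation: removal of a terminal methyl proton gives the extended trienolate, which is protonated kinetically at the α-carbon. The s-trans C3–C4 bond of 3 becomes the (3E) double bond, and any (3Z) isomer cannot adopt the s-cis diene conformation and is left behind in step 3.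

Step 3
Reactants: 4 methyl (3E)-5-methylhexa-3,5-dienoate; 5 2-methylprop-2-enal
Product: 6 methyl 2-[(1S,6R)-6-formyl-3,6-dimethylcyclohex-2-en-1-yl]acetate
Conditions: (3aR)-1-(2-methylphenyl)-3,3-diphenyltetrahydro-1H,3H-pyrrolo[1,2-c][1,3,2]oxazaborole·HNTf2 (10 mol %), CH2Cl2, −78 °C
Reagents that add atoms: none
Why: Enantioselective Diels–Alder reaction catalysed by a chiral cationic oxazaborolidine: both diene substituents raise the coefficient at the CH2 terminus of 4, which bonds to the β-carbon of the boron-bound enal, so C1' ends up next to the new quaternary C6'. The formyl-endo transition state of the (E)-diene places the CH2CO2Me group on C1' cis to the formyl group on C6', and the catalyst, which screens one enal face with a phenyl group, leaves the si face of the α-carbon open, setting C6' as R and thereby C1' as S.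

Step 4
Reactants: 6 methyl 2-[(1S,6R)-6-formyl-3,6-dimethylcyclohex-2-en-1-yl]acetate
Product: 7 methyl 2-[(1S,6S)-6-ethenyl-3,6-dimethylcyclohex-2-en-1-yl]acetate
Conditions: Ph3PCH3Br, KOt-Bu, THF, 0 °C to rt
Reagents that add atoms: methyltriphenylphosphonium bromide, C[P+](c1ccccc1)(c1ccccc1)c1ccccc1.[Br-]
Why: Wittig methylenation of a non-enolisable α-quaternary aldehyde; the unstabilised ylide reacts with the formyl group far faster than with the methyl ester at 0 °C, and neither stereocentre carries an acidic hydrogen.

Step 5
Reactants: 7 methyl 2-[(1S,6S)-6-ethenyl-3,6-dimethylcyclohex-2-en-1-yl]acetate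
Product: 9 methyl (2RS)-2-[(1R,6S)-6-ethenyl-3,6-dimethylcyclohex-2-en-1-yl]-3,3-dimethoxypropanoate, via silyl ketene acetal 8 (not isolated)
Conditions: LiN(i-Pr)2, THF, −78 °C, then Me3SiCl; solvent exchange to CH2Cl2; HC(OMe)3, Me3SiOTf (10 mol %), −78 °C
Reagents that add atoms: trimethyl orthoformate, COC(OC)OC
Why: Mukaiyama-type addition: the lithium enolate of 7 is O-silylated to 8, and the silyl triflate turns the orthoformate into a dimethoxycarbenium ion that is attacked by the nucleophilic α-carbon, giving the β,β-dimethoxy ester directly with loss of methoxytrimethylsilane. The new centre at C2 forms unselectively, which does not matter because this carbon becomes the aromatic C6; the stabilised carbenium ion should not attack the isolated alkenes at −78 °C.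

Step 6
Reactants: 9 methyl (2RS)-2-[(1R,6S)-6-ethenyl-3,6-dimethylcyclohex-2-en-1-yl]-3,3-dimethoxypropanoate
Product: 10 (2RS)-2-[(1R,6S)-6-ethenyl-3,6-dimethylcyclohex-2-en-1-yl]-3,3-dimethoxypropanal
Conditions: i-Bu2AlH (1.1 equiv), CH2Cl2, −78 °C; MeOH, then aq. KNaC4H4O6
Reagents that add atoms: none
Why: Partial reduction of an ester by a dialkylaluminium hydride: at −78 °C the tetrahedral aluminium hemiacetal is held by the neighbouring acetal oxygens and releases the aldehyde only on work-up; crude 10 is used at once to avoid loss of methanol on silica.

Step 7
Reactants: 10 (2RS)-2-[(1R,6S)-6-ethenyl-3,6-dimethylcyclohex-2-en-1-yl]-3,3-dimethoxypropanal; 11 methyl acetoacetate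
Product: 13 methyl (5RS,6RS)-6-[(1R,6S)-6-ethenyl-3,6-dimethylcyclohex-2-en-1-yl]-5-hydroxy-7,7-dimethoxy-3-oxoheptanoate, via dilithium dienolate 12 (not isolated)
Conditions: 11, LiN(i-Pr)2 (2.1 equiv), THF, 0 °C; then 10, −78 °C; AcOH
Reagents that add atoms: none
Why: Aldol addition of the acetoacetate dianion: the terminal carbanion of 12 is its more nucleophilic site and should add to the formyl group within minutes at −78 °C, faster than it deprotonates the hindered α-position of 10. The two new centres form as a mixture and are both removed in steps 8 and 9.

Step 8
Reactants: 13 methyl (5RS,6RS)-6-[(1R,6S)-6-ethenyl-3,6-dimethylcyclohex-2-en-1-yl]-5-hydroxy-7,7-dimethoxy-3-oxoheptanoate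
Product: 14 methyl (6RS)-6-[(1R,6S)-6-ethenyl-3,6-dimethylcyclohex-2-en-1-yl]-7,7-dimethoxy-3,5-dioxoheptanoate
Conditions: Dess–Martin periodinane, NaHCO3, CH2Cl2, 0 °C to rt
Reagents that add atoms: none
Why: Dess–Martin oxidation of the secondary carbinol to the β,δ-diketo ester under hydrogencarbonate buffering, which keeps the acetal intact; partial loss of methanol from 14 to its enol ether would be harmless, since both forms give 15 in step 9.

Step 9
Reactants: 14 methyl (6RS)-6-[(1R,6S)-6-ethenyl-3,6-dimethylcyclohex-2-en-1-yl]-7,7-dimethoxy-3,5-dioxoheptanoate
Product: 17 methyl 5-[(1S,6S)-6-ethenyl-3,6-dimethylcyclohex-2-en-1-yl]-2,4-dihydroxybenzoate, via formyl diketo ester 15 (not isolated), via cyclohexenedione 16 (not isolated)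
Conditions: (a) 1 M aq. HCl, THF, 0 °C; (b) piperidine, AcOH (0.2 equiv each), toluene, 50 °C
Reagents that add atoms: none
Why: Aqueous acid first hydrolyses the β-keto acetal of 14 to the formyl diketo ester 15, which rests as its hydrogen-bonded hydroxymethylene tautomer. Piperidinium acetate then converts this masked aldehyde reversibly into an enaminone/iminium and enolises the β-keto ester, so that C2 of the chain attacks C7 in an intramolecular Knoevenagel–aldol condensation (6-exo-trig at the formyl carbon, enol-endo on the nucleophile side), forming the C4a–C5 bond of coumarin A. Loss of water gives cyclohexenedione 16, and enolisation of its two ketones aromatises the ring to the 2,4-dihydroxybenzoate 17, the former C3 and C5 oxygens becoming the C8a and C7 oxygens. The closest known reaction type is the biomimetic aldol cycloaromatisation of 3,5,7-tricarbonyl chains to resorcylates. No stereocentre is formed: the mixed centre at C6 of the chain becomes the aromatic C6, and C1' and C6' of ring C are not enolisable and pass through unchanged. The selectivity required is carbon over oxygen cyclisation: C2 is the only carbon acid that can reach C7 through a six-membered transition state (the more acidic C4 would close a four-membered ring), the buffered amine medium avoids the acid-promoted oxygen closure to a pyran-4-one, and aromatisation makes the carbon closure irreversible. Because the arene is created under weakly basic conditions, the new C7 phenol never meets strong acid, which would add it across the C2'=C3' double bond.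

Step 10
Reactants: 17 methyl 5-[(1S,6S)-6-ethenyl-3,6-dimethylcyclohex-2-en-1-yl]-2,4-dihydroxybenzoate
Product: 18 methyl 5-[(1S,6S)-6-ethenyl-3,6-dimethylcyclohex-2-en-1-yl]-2-hydroxy-4-methoxybenzoate
Conditions: MeI (1.1 equiv), K2CO3 (1.1 equiv), acetone, rt
Reagents that add atoms: iodomethane, CI
Why: Williamson methylation under mono-deprotonation: the hydroxyl para to the ester is the more acidic and the free one, while the ortho-hydroxyl is held in a hydrogen bond to the ester carbonyl, so one equivalent of base and iodomethane should give the 4-methyl ether, the future C7 methoxy group.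

Step 11
Reactants: 18 methyl 5-[(1S,6S)-6-ethenyl-3,6-dimethylcyclohex-2-en-1-yl]-2-hydroxy-4-methoxybenzoate
Product: 19 4-[(1S,6S)-6-ethenyl-3,6-dimethylcyclohex-2-en-1-yl]-2-(hydroxymethyl)-5-methoxyphenol
Conditions: LiAlH4, THF, 0 °C to rt
Reagents that add atoms: none
Why: Hydride reduction of the salicylate ester to the benzylic alcohol (excess reagent, since the phenol consumes one hydride); the alkenes are inert, and the electron-rich benzylic alcohol is worked up without acid and oxidised directly.

Step 12
Reactants: 19 4-[(1S,6S)-6-ethenyl-3,6-dimethylcyclohex-2-en-1-yl]-2-(hydroxymethyl)-5-methoxyphenol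
Product: 20 5-[(1S,6S)-6-ethenyl-3,6-dimethylcyclohex-2-en-1-yl]-2-hydroxy-4-methoxybenzaldehyde
Conditions: MnO2 (activated, excess), CH2Cl2, rt
Reagents that add atoms: none
Why: Chemoselective oxidation of the benzylic alcohol by activated manganese dioxide to the salicylaldehyde; isolated alkenes and the phenol are untouched and the reagent does not over-oxidise.

Step 13
Reactants: 20 5-[(1S,6S)-6-ethenyl-3,6-dimethylcyclohex-2-en-1-yl]-2-hydroxy-4-methoxybenzaldehyde
Product: 22 6-[(1S,6S)-6-ethenyl-3,6-dimethylcyclohex-2-en-1-yl]-7-methoxy-2H-chromen-2-one, via aryl ester ylide 21 (not isolated)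
Conditions: Ph3P=C=C=O, toluene, 90 °C
Reagents that add atoms: (triphenylphosphoranylidene)ketene, O=C=C=P(c1ccccc1)(c1ccccc1)c1ccccc1
Why: The phenol adds across the C=C bond of the cumulated ylide to give ester ylide 21, whose intramolecular Wittig reaction with the ortho-formyl group closes the pyranone. The ring enforces the cis C3=C4 bond, so no separate isomerisation or high-temperature lactonisation is needed and the 1,5-diene of ring C is not put at thermal risk.

Step 14
Reactants: 23 umbelliferone (7-hydroxy-2H-chromen-2-one)
Product: 24 7-hydroxy-8-iodo-2H-chromen-2-one
Conditions: I2, KI, aq. NH3, 0 °C to rt; then dilute HCl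
Reagents that add atoms: iodine, II
Why: Electrophilic iodination of the phenoxide: in 7-hydroxycoumarins the position between the hydroxyl group and the ring oxygen (C8) is the most nucleophilic, so one equivalent of iodine should give the 8-iodo compound; acidification re-closes any opened lactone.

Step 15
Reactants: 24 7-hydroxy-8-iodo-2H-chromen-2-one
Product: 25 8-iodo-7-methoxy-2H-chromen-2-one
Conditions: MeI, K2CO3, acetone, reflux
Reagents that add atoms: iodomethane, CI
Why: Williamson O-methylation of the phenol under mild carbonate conditions that leave the lactone intact.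

Step 16
Reactants: 22 6-[(1S,6S)-6-ethenyl-3,6-dimethylcyclohex-2-en-1-yl]-7-methoxy-2H-chromen-2-one; 25 8-iodo-7-methoxy-2H-chromen-2-one
Product: 26 6-[(1S,6S)-6-[(E)-2-(7-methoxy-2-oxo-2H-chromen-8-yl)ethenyl]-3,6-dimethylcyclohex-2-en-1-yl]-7-methoxy-2H-chromen-2-one
Conditions: Pd(OAc)2 (10 mol %), Bu4NCl, NaHCO3, DMF, 80 °C
Reagents that add atoms: none
Why: Heck reaction under ligand-free phase-transfer conditions: oxidative addition of the aryl iodide to zerovalent palladium, syn insertion of the terminal alkene with the aryl group going to the CH2 carbon, and syn β-hydride elimination, which is possible only toward the benzylic hydrogen because C6' is quaternary, so the E bridge forms and cannot migrate. The trisubstituted ring alkene and the two coumarin C3=C4 bonds are far less reactive toward insertion than the monosubstituted alkene.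

## Compound list

1 | 3-methylbut-2-enal | CC(C)=CC=O | starting material
2 | trimethyl phosphonoacetate | COC(=O)CP(=O)(OC)OC | starting material
3 | methyl (2E)-5-methylhexa-2,4-dienoate | COC(=O)/C=C/C=C(C)C | intermediate
4 | methyl (3E)-5-methylhexa-3,5-dienoate | COC(=O)C/C=C/C(C)=C | intermediate
5 | 2-methylprop-2-enal | CC(=C)C=O | starting material
6 | methyl 2-[(1S,6R)-6-formyl-3,6-dimethylcyclohex-2-en-1-yl]acetate | COC(=O)C[C@H]1C=C(C)CC[C@@]1(C)C=O | intermediate
7 | methyl 2-[(1S,6S)-6-ethenyl-3,6-dimethylcyclohex-2-en-1-yl]acetate | COC(=O)C[C@H]1C=C(C)CC[C@@]1(C)C=C | intermediate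
8 | ({2-[(1R,6S)-6-ethenyl-3,6-dimethylcyclohex-2-en-1-yl]-1-methoxyethenyl}oxy)trimethylsilane | COC(O[Si](C)(C)C)=C[C@H]1C=C(C)CC[C@@]1(C)C=C | intermediate (not isolated)
9 | methyl (2RS)-2-[(1R,6S)-6-ethenyl-3,6-dimethylcyclohex-2-en-1-yl]-3,3-dimethoxypropanoate | COC(=O)C(C(OC)OC)[C@H]1C=C(C)CC[C@@]1(C)C=C | intermediate
10 | (2RS)-2-[(1R,6S)-6-ethenyl-3,6-dimethylcyclohex-2-en-1-yl]-3,3-dimethoxypropanal | O=CC(C(OC)OC)[C@H]1C=C(C)CC[C@@]1(C)C=C | intermediate
11 | methyl acetoacetate (methyl 3-oxobutanoate) | COC(=O)CC(C)=O | starting material
12 | dilithium 1-methoxybuta-1,3-diene-1,3-diolate (dianion of 11) | [Li+].[Li+].COC([O-])=CC([O-])=C | intermediate (not isolated)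
13 | methyl (5RS,6RS)-6-[(1R,6S)-6-ethenyl-3,6-dimethylcyclohex-2-en-1-yl]-5-hydroxy-7,7-dimethoxy-3-oxoheptanoate | COC(=O)CC(=O)CC(O)C(C(OC)OC)[C@H]1C=C(C)CC[C@@]1(C)C=C | intermediate
14 | methyl (6RS)-6-[(1R,6S)-6-ethenyl-3,6-dimethylcyclohex-2-en-1-yl]-7,7-dimethoxy-3,5-dioxoheptanoate | COC(=O)CC(=O)CC(=O)C(C(OC)OC)[C@H]1C=C(C)CC[C@@]1(C)C=C | intermediate
15 | methyl (6RS)-6-[(1R,6S)-6-ethenyl-3,6-dimethylcyclohex-2-en-1-yl]-3,5,7-trioxoheptanoate (drawn as the aldehyde tautomer) | COC(=O)CC(=O)CC(=O)C(C=O)[C@H]1C=C(C)CC[C@@]1(C)C=C | intermediate (not isolated)
16 | methyl 3-[(1R,6S)-6-ethenyl-3,6-dimethylcyclohex-2-en-1-yl]-4,6-dioxocyclohex-1-ene-1-carboxylate | COC(=O)C1=CC([C@H]2C=C(C)CC[C@@]2(C)C=C)C(=O)CC1=O | intermediate (not isolated)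
17 | methyl 5-[(1S,6S)-6-ethenyl-3,6-dimethylcyclohex-2-en-1-yl]-2,4-dihydroxybenzoate | COC(=O)c1cc([C@H]2C=C(C)CC[C@@]2(C)C=C)c(O)cc1O | intermediate
18 | methyl 5-[(1S,6S)-6-ethenyl-3,6-dimethylcyclohex-2-en-1-yl]-2-hydroxy-4-methoxybenzoate | COC(=O)c1cc([C@H]2C=C(C)CC[C@@]2(C)C=C)c(OC)cc1O | intermediate
19 | 4-[(1S,6S)-6-ethenyl-3,6-dimethylcyclohex-2-en-1-yl]-2-(hydroxymethyl)-5-methoxyphenol | OCc1cc([C@H]2C=C(C)CC[C@@]2(C)C=C)c(OC)cc1O | intermediate
20 | 5-[(1S,6S)-6-ethenyl-3,6-dimethylcyclohex-2-en-1-yl]-2-hydroxy-4-methoxybenzaldehyde | O=Cc1cc([C@H]2C=C(C)CC[C@@]2(C)C=C)c(OC)cc1O | intermediate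
21 | 4-[(1S,6S)-6-ethenyl-3,6-dimethylcyclohex-2-en-1-yl]-2-formyl-5-methoxyphenyl (triphenyl-λ5-phosphanylidene)acetate | O=Cc1cc([C@H]2C=C(C)CC[C@@]2(C)C=C)c(OC)cc1OC(=O)C=P(c1ccccc1)(c1ccccc1)c1ccccc1 | intermediate (not isolated)
22 | 6-[(1S,6S)-6-ethenyl-3,6-dimethylcyclohex-2-en-1-yl]-7-methoxy-2H-chromen-2-one | COc1cc2oc(=O)ccc2cc1[C@H]1C=C(C)CC[C@@]1(C)C=C | intermediate
23 | umbelliferone (7-hydroxy-2H-chromen-2-one) | O=c1ccc2ccc(O)cc2o1 | starting material
24 | 7-hydroxy-8-iodo-2H-chromen-2-one | O=c1ccc2ccc(O)c(I)c2o1 | intermediate
25 | 8-iodo-7-methoxy-2H-chromen-2-one | COc1ccc2ccc(=O)oc2c1I | intermediate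
26 | 6-[(1S,6S)-6-[(E)-2-(7-methoxy-2-oxo-2H-chromen-8-yl)ethenyl]-3,6-dimethylcyclohex-2-en-1-yl]-7-methoxy-2H-chromen-2-one | COc1cc2oc(=O)ccc2cc1[C@H]1C=C(C)CC[C@@]1(C)/C=C/c1c(OC)ccc2ccc(=O)oc12 | target

## Step count and least certain steps

Total step count: 16. Longest linear sequence: 14 steps (steps 1–13 and 16); steps 14 and 15 make iodide 25.

Step 9 (key step). The most likely failure is closure through oxygen during the acid stage, where the C3 enol oxygen adds to the freed aldehyde and dehydrates to a pyran-4-one. The second risk is retro-Claisen loss of the formyl group once base and water are present together. The fallback never exposes the tricarbonyl chain to acid and sets out from 7 and 11. Dianion 12 is acylated by ester 7 to give methyl 6-[(1S,6S)-6-ethenyl-3,6-dimethylcyclohex-2-en-1-yl]-3,5-dioxohexanoate F1. Its trianion (LiN(i-Pr)2, 3.3 equiv, THF) is formylated at the terminal carbon with methyl formate, which generates 15 directly as its enolate under aprotic basic conditions. A buffered aqueous work-up (pH about 8–9) lets it close and aromatise, and the route is rejoined at 17.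

Step 3. The most likely failure is incomplete facial control, because the ester of 4 competes with 5 for the boron centre and an uncatalysed background reaction is possible. The α-methyl group may also erode the endo preference. The fallback sets out from 4 and 5 and runs the cycloaddition with EtAlCl2. This gives the racemic cis adduct, that is 6 together with its enantiomer methyl 2-[(1R,6S)-6-formyl-3,6-dimethylcyclohex-2-en-1-yl]acetate F2. The enantiomers are separated by preparative chromatography on a polysaccharide chiral stationary phase, and the route is rejoined at 6.

Step 5. The most likely failure is loss of methanol from the product under the silyl triflate, giving the enol ether, or protodesilylation of 8 back to 7. The fallback sets out from 7. Claisen formylation of its lithium enolate with methyl formate gives methyl (2RS)-2-[(1R,6S)-6-ethenyl-3,6-dimethylcyclohex-2-en-1-yl]-3-oxopropanoate F3. Acetalisation with HC(OMe)3 in MeOH and catalytic pyridinium p-toluenesulfonate then returns to the route at 9.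

Step 6. The most likely failure is over-reduction to the primary alcohol, or elimination of methanol from the β,β-dimethoxy aldehyde during work-up. The fallback sets out from 9. Exhaustive reduction with LiAlH4 gives (2RS)-2-[(1R,6S)-6-ethenyl-3,6-dimethylcyclohex-2-en-1-yl]-3,3-dimethoxypropan-1-ol F4. Buffered Dess–Martin oxidation of F4 then returns to the route at 10.

Step 13. The most likely failure is slow acylation of the chelated, hindered phenol by the cumulated ylide, which would allow intermolecular Wittig oligomerisation. The fallback sets out from 20. Olefination with Ph3P=CHCO2Me at rt gives methyl (2E)-3-{5-[(1S,6S)-6-ethenyl-3,6-dimethylcyclohex-2-en-1-yl]-2-hydroxy-4-methoxyphenyl}prop-2-enoate F5. Irradiation at 365 nm isomerises it to the Z ester, which lactonises with loss of methanol, and the route is rejoined at 22.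

Step 16. The most likely failure is slow insertion, since the aryl iodide is flanked by two ortho substituents and the alkene sits on a quaternary carbon. Catalyst decomposition and proto-deiodination would then take over. The fallback changes how the arylpalladium species is generated and sets out from 25. Miyaura borylation (B2pin2, PdCl2(dppf), KOAc, dioxane, 80 °C) gives 7-methoxy-8-(4,4,5,5-tetramethyl-1,3,2-dioxaborolan-2-yl)-2H-chromen-2-one F6. F6 is then coupled with 22 in an oxidative boron-Heck reaction (Pd(OAc)2, benzoquinone, DMF, 50 °C), in which transmetalation to ligand-poor divalent palladium replaces oxidative addition, and the route is rejoined at 26.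

## Further compounds

F1 | step 9 | methyl 6-[(1S,6S)-6-ethenyl-3,6-dimethylcyclohex-2-en-1-yl]-3,5-dioxohexanoate | COC(=O)CC(=O)CC(=O)C[C@H]1C=C(C)CC[C@@]1(C)C=C
F2 | step 3 | methyl 2-[(1R,6S)-6-formyl-3,6-dimethylcyclohex-2-en-1-yl]acetate | COC(=O)C[C@@H]1C=C(C)CC[C@]1(C)C=O
F3 | step 5 | methyl (2RS)-2-[(1R,6S)-6-ethenyl-3,6-dimethylcyclohex-2-en-1-yl]-3-oxopropanoate | COC(=O)C(C=O)[C@H]1C=C(C)CC[C@@]1(C)C=C
F4 | step 6 | (2RS)-2-[(1R,6S)-6-ethenyl-3,6-dimethylcyclohex-2-en-1-yl]-3,3-dimethoxypropan-1-ol | OCC(C(OC)OC)[C@H]1C=C(C)CC[C@@]1(C)C=C
F5 | step 13 | methyl (2E)-3-{5-[(1S,6S)-6-ethenyl-3,6-dimethylcyclohex-2-en-1-yl]-2-hydroxy-4-methoxyphenyl}prop-2-enoate | COC(=O)/C=C/c1cc([C@H]2C=C(C)CC[C@@]2(C)C=C)c(OC)cc1O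
F6 | step 16 | 7-methoxy-8-(4,4,5,5-tetramethyl-1,3,2-dioxaborolan-2-yl)-2H-chromen-2-one | COc1ccc2ccc(=O)oc2c1B1OC(C)(C)C(C)(C)O1
A1 | alternative 1 | (6S)-6-[(E)-2-(7-methoxy-2-oxo-2H-chromen-6-yl)ethenyl]-3,6-dimethyloxan-2-one | CC1CC[C@@](C)(/C=C/c2cc3ccc(=O)oc3cc2OC)OC1=O
A2 | alternative 1 | (1R,2R)-2-(7-methoxy-2-oxo-2H-chromen-6-yl)-1,4-dimethylcyclohex-3-ene-1-carboxylic acid | COc1cc2oc(=O)ccc2cc1[C@H]1C=C(C)CC[C@@]1(C)C(=O)O
A3 | alternative 2 | (2R)-2-[(1R)-1-(7-methoxy-2-oxo-2H-chromen-6-yl)prop-2-en-1-yl]-2,5-dimethylhex-5-enal | COc1cc2oc(=O)ccc2cc1[C@@H](C=C)[C@](C)(C=O)CCC(C)=C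
A4 | alternative 2 | (1R,2R)-2-(7-methoxy-2-oxo-2H-chromen-6-yl)-1,4-dimethylcyclohex-3-ene-1-carbaldehyde | COc1cc2oc(=O)ccc2cc1[C@H]1C=C(C)CC[C@@]1(C)C=O
A5 | alternative 3 | 6-[(1S,6S)-6-[(E)-4-methoxybut-1-en-3-yn-1-yl]-3,6-dimethylcyclohex-2-en-1-yl]-7-methoxy-2H-chromen-2-one | COc1cc2oc(=O)ccc2cc1[C@H]1C=C(C)CC[C@@]1(C)/C=C/C#COC
A6 | alternative 3 | cyclobut-2-en-1-one | O=C1C=CC1
A7 | alternative 3 | 6-[(1S,6S)-6-[(E)-2-(2-hydroxy-6-methoxyphenyl)ethenyl]-3,6-dimethylcyclohex-2-en-1-yl]-7-methoxy-2H-chromen-2-one | COc1cc2oc(=O)ccc2cc1[C@H]1C=C(C)CC[C@@]1(C)/C=C/c1c(OC)cccc1O
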